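The numbers were chosen freely; the flask was simulated.

At the start of epsilon the partner feeds self-condensation faster than it feeds the left-handed substrate.

    2 partner → self-condensation product (k1 = 0.0161 /M/min, Ea1 = 68.0 kJ/mol)
    partner + catalyst + right-handed substrate → catalyst + right-handed product (k2 = 1.83 /M²/min, Ea2 = 42.0 kJ/mol)
    partner + protic impurity → quenched reagent (k3 = 0.0162 /M/min, Ea3 = 61.0 kJ/mol)
    partner + catalyst + left-handed substrate → catalyst + left-handed product (k4 = 5.06 /M²/min, Ea4 = 44.0 kJ/mol)
    (constants at 5 °C)

the same everywhere: left-handed substrate 0.10 M; partner 1.10 equiv; protic impurity 0.0200 M; catalyst 2.1 mol%; right-handed substrate 0.10 M; time 12 d

| flask | temperature | remark |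
|---|---|---|
| epsilon | 5 °C |  |
| delta | −35 °C |  |
| alpha |  | at −35 °C until 8.0 d, from then on at 5 °C |
| theta | −15 °C |  |

- catalyst is single-handed; left-handed substrate and right-handed substrate are mirror images of each other, charged as a racemate, each of them at the stated concentration
- a step written with two of one species runs at k times the square of its concentration and takes two of it each time
- the list of constants is for 5 °C, to be carried to other temperatures by the activation energies
- an excess is the difference of the two amounts in percent of their sum
- an excess is below zero if the other one leads

- which flask leads in excess of left-handed product over right-handed product ("all alike" within 1.5 percentage points) (epsilon / delta / alpha / theta / all alike)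
- excess of left-handed product over right-handed product at the end, epsilon
- excess of left-handed product over right-handed product at the end, delta
- excess of left-handed product over right-handed product at the end, alpha
- excess of left-handed product over right-handed product at the end, theta

**Warm ladder.** With substrates and impurity held at their charges, the first half-life of the partner by self-condensation in epsilon is 0.196 d. Its pseudo-first-order lifetimes are 0.654 d against the left-handed substrate, 1.81 d against the right-handed substrate and 2.14 d against the protic impurity. The run of 12 d is longer than each of these, so epsilon should consume its partner early and then stand still.

**Cold ladder.** The right-handed step speeds up by a factor 21 between −35 °C and 5 °C, so every other clock scales by that factor raised to the ratio of activation energies. In delta the half-life becomes 27.4 d, longer than the left-handed lifetime of 16.0 d, so these two rungs swap. The right-handed and impurity clocks become 38.2 d and 180 d.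

**Crossover fraction.** Epsilon gives 0.500 for the crossover fraction, the fraction of the partner charge at which its second-order and first-order losses are equal, which is the half-life times the summed inverse lifetimes. Above it the partner is lost mainly by second-order self-condensation, and below it by first-order routes. Integrating both losses gives the first-order routes a share equal to the fraction times ln(1 + its reciprocal). The catalysed routes hold 81.7% of that share in epsilon. Products should therefore take 44.9% of the partner charge, a conversion of 24.7% of both substrates together.

Delta gives 2.58, so products should take 79.6% of its partner charge once that charge is spent, a conversion of 43.8% of both substrates together. The first product formed carries an excess of 46.9% in epsilon, from a selectivity factor of 2.77, and 41.0% in delta. At a fixed selectivity factor excess falls as conversion grows, and epsilon has the higher first excess and the lower reckoned conversion with its partner spent, so this reckoning puts epsilon ahead.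

**The forecast.** It names epsilon as leader, with 35.2% (range 33.5% to 37%), delta 25.2%, alpha 22.9% and theta 26.9%. Its partner is “taken as 1.10 equiv on total substrate”, whereas the reckoning above charges it on the left-handed substrate, 0.110 M.

**At rest?** The flasks end at 41.8% for epsilon, 35.6% for delta, 35.9% for alpha and 37.2% for theta, so epsilon leads, and the forecast for epsilon stands 6.6 percentage points low. Epsilon is at rest: its partner stands at 0% by 6.00 d, products hold 43.5% of the partner charge against the reckoned 44.9%, and ten times the time changes nothing. Delta is still moving, with 31.3% of its partner present at 12.0 d. By 120 d that is 0.0875%, products hold 76.4% of the partner charge against the reckoned 79.6%, and the excess has fallen to 31.8%.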